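The earlier runs and the new flask are calculated with made-up constants; the scatter is artificial.

By the proposed steps one reagent goes in and one target comes out at each turn, so reagent, the catalyst intermediates and target together held the reagent charge throughout.

common to all: solid substrate 10 mM; free catalyst 0.50 mM
- north-east: reagent 5 mM; the very flask that is asked about, followed so far
- flask: reagent 5.00 mM; time 12 min

north-east run (percent of the solid substrate charged)

| time / min | target / % | solid substrate / % |
|---|---|---|
| 0.417 | 1.6 | 90.7 |
| 1.33 | 12.4 | 74.8 |
| 2.00 | 21.2 | 64.8 |
| 3.00 | 34.4 | 49.9 |
| 5.00 | 48.9 | 26.9 |
| 6.00 | 49.9 | 21.3 |

(scatter of a reading: 0.3 percentage points)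

- solid, in amounts per volume of the solution: solid substrate
- steps that have been proposed: reagent + free catalyst -> catalyst intermediate A; starting material + catalyst intermediate A <-> catalyst intermediate B; catalyst intermediate B -> catalyst intermediate C; catalyst intermediate C -> free catalyst + target; solid substrate <-> starting material
- at the start none of the solid substrate is in solution

- amount of target at 12 min, in percent of the solid substrate charged
- the change that raises the amount of target at 12 min, in percent of the solid substrate charged most ("none" if none brings more than 2 percentage points) (epsilon / gamma / alpha / theta / none)
- amount of target at 12 min, in percent of the solid substrate charged, after alpha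

- epsilon: doubling the amount of free catalyst, all else as stated
- gamma: doubling the dissolution coefficient of the solid substrate, all else as stated
- alpha: doubling the amount of reagent, all else as stated
- theta: doubling the solubility of the solid substrate, all else as stated

Set against the solid, that gave this flask a limit, the reagent charge over the solid charge:

ceiling = 5.00 mM / 10 mM = 50.0%

I called this the reagent ceiling, the bound that the limiting reagent puts on target, in percent of the solid charged.

In the first instants of this flask, at 0.417 min, solid and target together came to 92.3%, so the rest was in solution or on the catalyst. In the middle, target climbed steadily from 12.4% at 1.33 min to 34.4% at 3.00 min, a pace of 0.132 min⁻¹ as a fraction of the solid charged. At that pace the ceiling takes 3.80 min, well inside the 12 min asked. At the end, from 5.00 min to 6.00 min, target gained 1 percentage point and stood at 49.9%, closer to the ceiling than the scatter of 0.3 points, while the solid lost 5.6 points.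

So I committed to 50.0% for this flask. The division for the ceiling holds no catalyst, dissolving or solubility, so I chose alpha, doubling the reagent, which lifts it:

ceiling after alpha = 2 × 5.00 mM / 10 mM = 100%

At the same pace that takes 7.59 min, still inside 12 min. From 1.33 min to 3.00 min the solid in this flask fell faster than target rose, so dissolving kept ahead of the pace in that stretch, and I reckoned on just under 100%.

The forecast gave 50% (49.5% to 50.3%), chose alpha and put 90% (84% to 96%) on it, below my figure, saying “Catalysis lags slightly as reagent and dissolved substrate fall”.

    reagent + free catalyst → catalyst intermediate A (k = 79.1 L mol⁻¹ s⁻¹)
    starting material + catalyst intermediate A ⇌ catalyst intermediate B (K = 2260 L mol⁻¹, k = 48.5 L mol⁻¹ s⁻¹)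
    catalyst intermediate B → catalyst intermediate C (k = 0.624 s⁻¹)
    catalyst intermediate C → free catalyst + target (k = 7.18 s⁻¹)
    solid substrate ⇌ starting material, rate k5*(cs5 - [starting material]) while solid is left; crystals form when [starting material] > cs5 (solubility = 3.50 mM, k = 0.0118 s⁻¹)

This flask gave 50.0% at 12 min against its ceiling of 50.0%, and 99.2% after alpha against 100%. Turnover ran while reagent was there, 70.1% of its charge at 1.20 min with catalyst intermediate A at 77.4% of the catalyst, and 0.107% at 6.00 min; dissolving went on past that, and at 12.0 min the solid charged stood as 15.1% solid and 34.9% starting material. The neighbour flask with 3.0 mM of reagent has a ceiling of 30.0% by the same division, and it gave 30.0% at 12 min, with 35.0% of the solid charged as starting material.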